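**Retrosynthetic overview**

- The route rests on C2 of the dihydrobenzofuran (O1, C2, C3, C3a, C4 to C7, C7a). C2 is an allylic ether carbon, so the O1–C2 bond is cut back to the C7a phenol and the internal terminus of a 2-methylallyl unit whose central carbon carries the methyl group.
- Last disconnection: the methylene bridge between C7 and C3 of the pyranone, made from the free C7–H, a formaldehyde iminium salt and the 4-hydroxy-2-pyranone.
- The cyclisation substrate comes from the (R)-acylphloroglucinol. Both ketone-flanking oxygens are masked as methoxymethyl ethers, the para oxygen is reverse-prenylated, a Claisen shift moves the prenyl group to carbon, and (E)-selective allylic oxidation and carbonate formation follow.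
- Ring order: the benzene ring is bought (phloroglucinol), the pyranone ring is built separately from pentan-3-one, the dihydrofuran ring is closed in the key step, and the two ring systems are joined last.

Key step: step 11

Remark on the chemistry: the (R,R)-bisphosphine is assumed to give the (2R)-ether from the (E)-carbonate; this sense of induction is not verified here, and if a first run shows the opposite sense, the (S,S)-ligand is used with nothing else changed.

**Route**

Step 1
Reactants: 1 phloroglucinol; 2 (R)-2-methylbutanoic acid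
Product: 4 (R)-2-methyl-1-(2,4,6-trihydroxyphenyl)butan-1-one, via (R)-2-methylbutanoyl chloride 3 (not isolated)
Conditions: 2, (COCl)2, DMF (cat.), CH2Cl2, 0 °C to rt; solution added to 1, AlCl3 (4 equiv), PhNO2, 0 °C to rt; 1 M HCl work-up
Reagents that add atoms: none
Why: Friedel–Crafts C-acylation of the strongly activated triol stops after one acyl group because the ketone deactivates the ring, and the α-carbon of 2, which sees no base, should pass through the acid chloride and the acylation without epimerisation.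

Step 2
Reactants: 4 (R)-2-methyl-1-(2,4,6-trihydroxyphenyl)butan-1-one
Product: 5 (R)-1-[2,6-dihydroxy-4-(triisopropylsilyloxy)phenyl]-2-methylbutan-1-one
Conditions: i-Pr3SiCl (1.05 equiv), imidazole, DMF, 0 °C
Reagents that add atoms: triisopropylsilyl chloride, CC(C)[Si](Cl)(C(C)C)C(C)C
Why: Selective O-silylation, since the para hydroxyl is the most acidic and least hindered one while the two ortho hydroxyls flank the acyl group and hydrogen-bond to the carbonyl, so a bulky silyl chloride in slight excess should take the para oxygen only.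

Step 3
Reactants: 5 (R)-1-[2,6-dihydroxy-4-(triisopropylsilyloxy)phenyl]-2-methylbutan-1-one
Product: 6 (R)-1-[2,6-bis(methoxymethoxy)-4-(triisopropylsilyloxy)phenyl]-2-methylbutan-1-one
Conditions: NaH (2.1 equiv), THF/DMF, 0 °C; MeOCH2Cl (2.6 equiv), 0 °C to rt
Reagents that add atoms: chloromethyl methyl ether, COCCl
Why: Williamson-type O-alkylation of both phenoxides, in which NaH is needed for the hydrogen-bonded hydroxyl and is limited to what the two phenols consume, so that no base is left to enolise the ketone.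

Step 4
Reactants: 6 (R)-1-[2,6-bis(methoxymethoxy)-4-(triisopropylsilyloxy)phenyl]-2-methylbutan-1-one
Product: 7 (R)-1-[4-hydroxy-2,6-bis(methoxymethoxy)phenyl]-2-methylbutan-1-one
Conditions: Bu4NF (1.1 equiv), AcOH (1.1 equiv), THF, 0 °C to rt
Reagents that add atoms: none
Why: Fluoride-mediated desilylation of an aryl silyl ether, which leaves the acetal ethers untouched and, being buffered, does not expose the ketone to base.

Step 5
Reactants: 8 2-methylbut-3-en-2-ol
Product: 9 tert-butyl 2-methylbut-3-en-2-yl carbonate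
Conditions: n-BuLi, THF, −78 to 0 °C; (t-BuOCO)2O, 0 °C to rt
Reagents that add atoms: di-tert-butyl dicarbonate, CC(C)(C)OC(=O)OC(=O)OC(C)(C)C
Why: O-acylation of the lithium alkoxide of the tertiary allylic alcohol by the dicarbonate is the standard way to this reverse-prenyl donor.

Step 6
Reactants: 7 (R)-1-[4-hydroxy-2,6-bis(methoxymethoxy)phenyl]-2-methylbutan-1-one; 9 tert-butyl 2-methylbut-3-en-2-yl carbonate
Product: 10 (R)-1-[2,6-bis(methoxymethoxy)-4-(2-methylbut-3-en-2-yloxy)phenyl]-2-methylbutan-1-one
Conditions: Pd(PPh3)4 (5 mol %), THF, 0 to 5 °C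
Reagents that add atoms: none
Why: Tsuji–Trost O-allylation, in which zerovalent palladium ionises 9 with loss of CO2, the tert-butoxide set free deprotonates the phenol, and at low temperature the phenoxide attacks the more substituted terminus of the 1,1-dimethylallyl complex to give the kinetic tertiary ether.

Step 7
Reactants: 10 (R)-1-[2,6-bis(methoxymethoxy)-4-(2-methylbut-3-en-2-yloxy)phenyl]-2-methylbutan-1-one
Product: 12 (R)-1-[4-(tert-butyldimethylsilyloxy)-2,6-bis(methoxymethoxy)-3-(3-methylbut-2-en-1-yl)phenyl]-2-methylbutan-1-one, via C-prenyl phenol 11 (not isolated)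
Conditions: DMF, 120 °C; then rt, t-BuMe2SiCl, imidazole
Reagents that add atoms: tert-butyldimethylsilyl chloride, CC(C)(C)[Si](C)(C)Cl
Why: Aromatic Claisen rearrangement ([3,3]) carries the allyl unit, with its ends exchanged, to one of the two equivalent free ortho carbons and returns the para phenol 11, which is silylated in the same flask so that the oxidant of the next step meets no free phenol.

Step 8
Reactants: 12 (R)-1-[4-(tert-butyldimethylsilyloxy)-2,6-bis(methoxymethoxy)-3-(3-methylbut-2-en-1-yl)phenyl]-2-methylbutan-1-one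
Product: 13 (R)-1-[4-(tert-butyldimethylsilyloxy)-3-[(E)-4-hydroxy-3-methylbut-2-en-1-yl]-2,6-bis(methoxymethoxy)phenyl]-2-methylbutan-1-one
Conditions: SeO2 (0.3 equiv), t-BuOOH (3 equiv), CH2Cl2, 0 °C to rt, stopped short of full conversion
Reagents that add atoms: selenium dioxide, O=[Se]=O (delivers the new oxygen); tert-butyl hydroperoxide, CC(C)(C)OO (terminal oxidant that restores SeO2)
Why: Riley allylic oxidation (ene reaction, then [2,3]-shift) of a trisubstituted alkene attacks the more substituted end and there the methyl trans to the chain, which should give the (E)-allylic alcohol and leave the benzylic CH2 alone.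

Step 9
Reactants: 13 (R)-1-[4-(tert-butyldimethylsilyloxy)-3-[(E)-4-hydroxy-3-methylbut-2-en-1-yl]-2,6-bis(methoxymethoxy)phenyl]-2-methylbutan-1-one
Product: 14 (R)-1-[4-(tert-butyldimethylsilyloxy)-3-[(E)-4-(methoxycarbonyloxy)-3-methylbut-2-en-1-yl]-2,6-bis(methoxymethoxy)phenyl]-2-methylbutan-1-one
Conditions: ClCO2Me, pyridine, CH2Cl2, 0 °C
Reagents that add atoms: methyl chloroformate, COC(=O)Cl
Why: Acylation of the primary allylic alcohol, the only free hydroxyl in 13, gives the carbonate leaving group.

Step 10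
Reactants: 14 (R)-1-[4-(tert-butyldimethylsilyloxy)-3-[(E)-4-(methoxycarbonyloxy)-3-methylbut-2-en-1-yl]-2,6-bis(methoxymethoxy)phenyl]-2-methylbutan-1-one
Product: 15 (R)-1-[4-hydroxy-3-[(E)-4-(methoxycarbonyloxy)-3-methylbut-2-en-1-yl]-2,6-bis(methoxymethoxy)phenyl]-2-methylbutan-1-one
Conditions: Bu4NF (1.1 equiv), AcOH (1.1 equiv), THF, 0 °C
Reagents that add atoms: none
Why: Buffered fluoride desilylation frees the phenol in its protonated form, so neither the carbonate nor the acetals are attacked.

Step 11
Reactants: 15 (R)-1-[4-hydroxy-3-[(E)-4-(methoxycarbonyloxy)-3-methylbut-2-en-1-yl]-2,6-bis(methoxymethoxy)phenyl]-2-methylbutan-1-one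
Product: 16 (R)-1-[(R)-4,6-bis(methoxymethoxy)-2-(prop-1-en-2-yl)-2,3-dihydrobenzofuran-5-yl]-2-methylbutan-1-one
Conditions: Pd2(dba)3·CHCl3 (2.5 mol %), (1R,2R)-N,N′-bis[2-(diphenylphosphino)benzoyl]cyclohexane-1,2-diamine (7.5 mol %), AcOH (1 equiv), CH2Cl2, rt
Reagents that add atoms: none
Why: Zerovalent palladium ionises the (E)-allylic carbonate with loss of CO2 and methoxide, giving an η3-allyl complex over C2, the methyl-bearing carbon and the terminal CH2, and the para phenol, deprotonated by the methoxide, attacks it on the face away from the metal. This is the asymmetric Tsuji–Trost O-alkylation of a phenol by a trisubstituted allylic carbonate, a reaction type established for 2-isopropenyl-2,3-dihydrobenzofurans. The dihydrofuran closes in the 5-exo mode at C2, because attack at the CH2 terminus would need a seven-membered ring, and this leaves the isopropenyl group. C2 is set by the chiral pocket of the bisphosphine: the two diastereomeric allyl complexes interconvert through the η1 form faster than they cyclise (the acetic acid keeps the phenol largely protonated and so slows closure), and the faster-closing complex decides the configuration, here (R). The step needs O7a and not O4 to attack, which the acetal groups on the two ketone-flanking oxygens secure, and it needs the (R)-configured α-carbon of the ketone to survive, which it should because no base stronger than the buffered phenoxide is present.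

Step 12
Reactants: 16 (R)-1-[(R)-4,6-bis(methoxymethoxy)-2-(prop-1-en-2-yl)-2,3-dihydrobenzofuran-5-yl]-2-methylbutan-1-one
Product: 17 (R)-1-[(R)-4,6-dihydroxy-2-(prop-1-en-2-yl)-2,3-dihydrobenzofuran-5-yl]-2-methylbutan-1-one
Conditions: TsOH·H2O (0.2 equiv), MeOH, 40 °C
Reagents that add atoms: none
Why: Acid-catalysed acetal exchange with methanol, which is especially easy for aryl methoxymethyl ethers next to a carbonyl, so catalytic acid should suffice and spare the allylic aryl ether and the isopropenyl group.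

Step 13
Reactants: 18 pentan-3-one
Product: 19 trimethyl(pent-2-en-3-yloxy)silane (E/Z mixture)
Conditions: Me3SiOSO2CF3, Et3N, CH2Cl2, 0 °C
Reagents that add atoms: trimethylsilyl trifluoromethanesulfonate, C[Si](C)(C)OS(=O)(=O)C(F)(F)F
Why: Soft enolisation and O-silylation of a symmetrical ketone gives one constitutional silyl enol ether, whose double-bond geometry is lost in the next step.

Step 14
Reactants: 19 trimethyl(pent-2-en-3-yloxy)silane
Product: 20 6-ethyl-4-hydroxy-5-methyl-2H-pyran-2-one
Conditions: ClCOCH2COCl, Et2O, −78 °C to rt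
Reagents that add atoms: malonyl dichloride, O=C(Cl)CC(=O)Cl
Why: C-acylation of the silyl enol ether by one acid chloride gives a β-diketo acid chloride whose enol oxygen lactonises onto the second acid chloride, the known pyranone synthesis from silyl enol ethers and malonyl dichloride.

Step 15
Reactants: 17 (R)-1-[(R)-4,6-dihydroxy-2-(prop-1-en-2-yl)-2,3-dihydrobenzofuran-5-yl]-2-methylbutan-1-one; 20 6-ethyl-4-hydroxy-5-methyl-2H-pyran-2-one
Product: 23 3-{[(2R)-4,6-dihydroxy-5-[(2R)-2-methylbutanoyl]-2-(prop-1-en-2-yl)-2,3-dihydro-1-benzofuran-7-yl]methyl}-6-ethyl-4-hydroxy-5-methyl-2H-pyran-2-one (CNP0199358.1), via pyranone Mannich base 21 (not isolated), via 3-methylidenepyran-2,4-dione 22 (not isolated)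
Conditions: 20 (1.3 equiv), (Me2N=CH2)I (1.3 equiv), CHCl3, rt, 1 h; then 17 (1 equiv), 40 °C
Reagents that add atoms: N,N-dimethylmethyleneiminium iodide (Eschenmoser's salt), C=[N+](C)C.[I-]
Why: Mannich reaction at C3 of the hydroxypyranone, loss of dimethylamine to the 3-methylidene pyran-2,4-dione and conjugate addition of C7 of 17, its only free and most electron-rich ring carbon, build the methylene bridge in the way known for phloroglucinol–pyranone dimers.

**Compound list**

1 | phloroglucinol (benzene-1,3,5-triol) | Oc1cc(O)cc(O)c1 | starting material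
2 | (R)-2-methylbutanoic acid | CC[C@@H](C)C(=O)O | starting material
3 | (R)-2-methylbutanoyl chloride | O=C(Cl)[C@H](C)CC | intermediate
4 | (R)-2-methyl-1-(2,4,6-trihydroxyphenyl)butan-1-one | O=C([C@H](C)CC)c1c(O)cc(O)cc1O | intermediate
5 | (R)-1-[2,6-dihydroxy-4-(triisopropylsilyloxy)phenyl]-2-methylbutan-1-one | O=C([C@H](C)CC)c1c(O)cc(O[Si](C(C)C)(C(C)C)C(C)C)cc1O | intermediate
6 | (R)-1-[2,6-bis(methoxymethoxy)-4-(triisopropylsilyloxy)phenyl]-2-methylbutan-1-one | O=C([C@H](C)CC)c1c(OCOC)cc(O[Si](C(C)C)(C(C)C)C(C)C)cc1OCOC | intermediate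
7 | (R)-1-[4-hydroxy-2,6-bis(methoxymethoxy)phenyl]-2-methylbutan-1-one | O=C([C@H](C)CC)c1c(OCOC)cc(O)cc1OCOC | intermediate
8 | 2-methylbut-3-en-2-ol | C=CC(C)(C)O | starting material
9 | tert-butyl 2-methylbut-3-en-2-yl carbonate | C=CC(C)(C)OC(=O)OC(C)(C)C | intermediate
10 | (R)-1-[2,6-bis(methoxymethoxy)-4-(2-methylbut-3-en-2-yloxy)phenyl]-2-methylbutan-1-one | O=C([C@H](C)CC)c1c(OCOC)cc(OC(C)(C)C=C)cc1OCOC | intermediate
11 | (R)-1-[4-hydroxy-2,6-bis(methoxymethoxy)-3-(3-methylbut-2-en-1-yl)phenyl]-2-methylbutan-1-one | CC(C)=CCc1c(OCOC)c(C(=O)[C@H](C)CC)c(OCOC)cc1O | intermediate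
12 | (R)-1-[4-(tert-butyldimethylsilyloxy)-2,6-bis(methoxymethoxy)-3-(3-methylbut-2-en-1-yl)phenyl]-2-methylbutan-1-one | CC(C)=CCc1c(OCOC)c(C(=O)[C@H](C)CC)c(OCOC)cc1O[Si](C)(C)C(C)(C)C | intermediate
13 | (R)-1-[4-(tert-butyldimethylsilyloxy)-3-[(E)-4-hydroxy-3-methylbut-2-en-1-yl]-2,6-bis(methoxymethoxy)phenyl]-2-methylbutan-1-one | OC/C(C)=C/Cc1c(OCOC)c(C(=O)[C@H](C)CC)c(OCOC)cc1O[Si](C)(C)C(C)(C)C | intermediate
14 | (R)-1-[4-(tert-butyldimethylsilyloxy)-3-[(E)-4-(methoxycarbonyloxy)-3-methylbut-2-en-1-yl]-2,6-bis(methoxymethoxy)phenyl]-2-methylbutan-1-one | COC(=O)OC/C(C)=C/Cc1c(OCOC)c(C(=O)[C@H](C)CC)c(OCOC)cc1O[Si](C)(C)C(C)(C)C | intermediate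
15 | (R)-1-[4-hydroxy-3-[(E)-4-(methoxycarbonyloxy)-3-methylbut-2-en-1-yl]-2,6-bis(methoxymethoxy)phenyl]-2-methylbutan-1-one | COC(=O)OC/C(C)=C/Cc1c(OCOC)c(C(=O)[C@H](C)CC)c(OCOC)cc1O | intermediate
16 | (R)-1-[(R)-4,6-bis(methoxymethoxy)-2-(prop-1-en-2-yl)-2,3-dihydrobenzofuran-5-yl]-2-methylbutan-1-one | C=C(C)[C@H]1Cc2c(OCOC)c(C(=O)[C@H](C)CC)c(OCOC)cc2O1 | intermediate
17 | (R)-1-[(R)-4,6-dihydroxy-2-(prop-1-en-2-yl)-2,3-dihydrobenzofuran-5-yl]-2-methylbutan-1-one | C=C(C)[C@H]1Cc2c(O)c(C(=O)[C@H](C)CC)c(O)cc2O1 | intermediate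
18 | pentan-3-one | CCC(=O)CC | starting material
19 | trimethyl(pent-2-en-3-yloxy)silane (E/Z mixture) | CC=C(CC)O[Si](C)(C)C | intermediate
20 | 6-ethyl-4-hydroxy-5-methyl-2H-pyran-2-one | CCc1oc(=O)cc(O)c1C | intermediate
21 | 3-[(dimethylamino)methyl]-6-ethyl-4-hydroxy-5-methyl-2H-pyran-2-one | CCc1oc(=O)c(CN(C)C)c(O)c1C | intermediate
22 | 6-ethyl-5-methyl-3-methylidene-2H-pyran-2,4(3H)-dione | C=C1C(=O)OC(CC)=C(C)C1=O | intermediate
23 | 3-{[(2R)-4,6-dihydroxy-5-[(2R)-2-methylbutanoyl]-2-(prop-1-en-2-yl)-2,3-dihydro-1-benzofuran-7-yl]methyl}-6-ethyl-4-hydroxy-5-methyl-2H-pyran-2-one | C=C(C)[C@H]1Cc2c(O)c(C(=O)[C@H](C)CC)c(O)c(Cc3c(O)c(C)c(CC)oc3=O)c2O1 | target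

**Totals**

Total step count: 15.
Longest linear sequence: 12 steps (steps 1 to 4, 6 to 12 and 15).

**Steps most likely to fail**

Step 11. The risks are weak face discrimination between the two allyl complexes (or closure in the wrong sense) and β-hydride loss from the allyl complex to a diene. The fallback leaves the route at 12 and sets C2 by reagent-controlled epoxidation. Shi epoxidation of the prenyl double bond with the L-fructose-derived ketone catalyst and KHSO5 (K2CO3 buffer, MeCN/dimethoxymethane/water, 0 °C) should give (R)-1-[4-(tert-butyldimethylsilyloxy)-3-{[(S)-3,3-dimethyloxiran-2-yl]methyl}-2,6-bis(methoxymethoxy)phenyl]-2-methylbutan-1-one F1. Bu4NF in THF then frees the epoxy phenol (R)-1-[3-{[(S)-3,3-dimethyloxiran-2-yl]methyl}-4-hydroxy-2,6-bis(methoxymethoxy)phenyl]-2-methylbutan-1-one F2. Its phenoxide opens the oxirane at the secondary carbon (5-exo, inversion) in the same flask to give (R)-1-[(R)-2-(2-hydroxypropan-2-yl)-4,6-bis(methoxymethoxy)-2,3-dihydrobenzofuran-5-yl]-2-methylbutan-1-one F3. Dehydration of the tertiary alcohol toward a methyl group with the Burgess reagent (MeO2C–N(−)–SO2–N(+)Et3, toluene, 60 °C) comes back to the route at 16.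

Step 8. The risks are over-oxidation of the allylic alcohol to the enal and oxidative attack on the electron-rich ring, which leave little alcohol at useful conversion. The fallback sets out from 12. Olefin cross-metathesis with methacrolein (second-generation Grubbs catalyst RuCl2(=CHPh)(PCy3)(H2IMes), CH2Cl2, 40 °C) exchanges the isopropylidene end with loss of 2-methylpropene and should give (E)-4-[6-(tert-butyldimethylsilyloxy)-2,4-bis(methoxymethoxy)-3-[(R)-2-methylbutanoyl]phenyl]-2-methylbut-2-enal F4. Luche reduction of the aldehyde (NaBH4, CeCl3·7H2O, MeOH, −40 °C), which the hindered aryl ketone should outlast, comes back to the route at 13.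

Step 15. The risk is that the pyranone captures its own methylidene derivative, which gives the symmetrical bis-pyranone and starves the cross-coupling. The fallback sets out from 17 and puts the latent electrophile on the other partner. Mannich reaction of 17 alone with (Me2N=CH2)I (CH2Cl2, rt) should give (R)-1-[(R)-7-[(dimethylamino)methyl]-4,6-dihydroxy-2-(prop-1-en-2-yl)-2,3-dihydrobenzofuran-5-yl]-2-methylbutan-1-one F5. Heating F5 with 20 (dioxane, 90 °C) expels dimethylamine to an ortho-quinone methide that is captured at C3 of the pyranone, which comes back to the route at 23.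

**Further compounds**

F1 | step 11 | (R)-1-[4-(tert-butyldimethylsilyloxy)-3-{[(S)-3,3-dimethyloxiran-2-yl]methyl}-2,6-bis(methoxymethoxy)phenyl]-2-methylbutan-1-one | CC1(C)O[C@H]1Cc1c(OCOC)c(C(=O)[C@H](C)CC)c(OCOC)cc1O[Si](C)(C)C(C)(C)C
F2 | step 11 | (R)-1-[3-{[(S)-3,3-dimethyloxiran-2-yl]methyl}-4-hydroxy-2,6-bis(methoxymethoxy)phenyl]-2-methylbutan-1-one | CC1(C)O[C@H]1Cc1c(OCOC)c(C(=O)[C@H](C)CC)c(OCOC)cc1O
F3 | step 11 | (R)-1-[(R)-2-(2-hydroxypropan-2-yl)-4,6-bis(methoxymethoxy)-2,3-dihydrobenzofuran-5-yl]-2-methylbutan-1-one | CC(C)(O)[C@H]1Cc2c(OCOC)c(C(=O)[C@H](C)CC)c(OCOC)cc2O1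
F4 | step 8 | (E)-4-[6-(tert-butyldimethylsilyloxy)-2,4-bis(methoxymethoxy)-3-[(R)-2-methylbutanoyl]phenyl]-2-methylbut-2-enal | O=C/C(C)=C/Cc1c(OCOC)c(C(=O)[C@H](C)CC)c(OCOC)cc1O[Si](C)(C)C(C)(C)C
F5 | step 15 | (R)-1-[(R)-7-[(dimethylamino)methyl]-4,6-dihydroxy-2-(prop-1-en-2-yl)-2,3-dihydrobenzofuran-5-yl]-2-methylbutan-1-one | C=C(C)[C@H]1Cc2c(O)c(C(=O)[C@H](C)CC)c(O)c(CN(C)C)c2O1
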